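The data were generated by integration from invented constants, and the scatter is random.

**The questions.** 4 questions stood on the gamma flask at 3.0 d, and I had its own course and the denser beta run to answer them.

in all of them: X 5 mol%

| charge | Q | J | E | remark | time |
|---|---|---|---|---|---|
| gamma | 0.40 M | 2 equiv | 1.2 equiv | the very flask that is asked about, followed so far |  |
| beta | 0.80 M | 2 equiv | 1.2 equiv | run made earlier |  |
| flask | 0.40 M | 2.00 equiv | 1.20 equiv |  | 3.0 d |

- gamma (time / h: G / %, Q / %): 3.00: 6.4, 93.5; 6.00: 14.5, 84.3; 12.0: 33.7, 67.9; 25.0: 48.7, 52.5; 40.0: 54.6, 45.4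
- beta (time / h: G / %, Q / %): 0.333: 0.4, 99.1; 0.667: 0.4, 97.4; 1.00: 1.9, 98.0; 2.00: 7.1, 93.2; 4.00: 15.8, 85.4

(scatter of a reading: 1 percentage point)

- given per volume of solution although it is solid: E
- G taken out counts as made
- at the start none of E is in solution
- additions bring no volume worth counting

- winter: at 3.0 d add Q, 50.0% of the amount charged, then wait 20 h
- spring: change nothing and wait 20 h more
- dusk: at 3.0 d take out 90% of the G then present, then wait 20 h
- dawn: at 3.0 d add X, 100% of the amount charged, then wait 20 h

1. G, in percent of the Q first charged, at 3.0 d
2. the remedy with the largest gain of G, or "none" below 2 percentage points (winter / spring / dusk / dawn / none)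
3. G present, with what was taken out counted in, in percent of the Q first charged, after winter
4. G present, with what was taken out counted in, in percent of the Q first charged, after dawn

**One constant.** In gamma, G and Q summed to 100% at the last reading, so I first read Q as decaying pseudo-first-order, with 0.0198 h⁻¹ between 12.0 h and 25.0 h. But the next interval gave 0.00969 h⁻¹, less, so that estimate fell.

**One X.** Beta reached 15.8% of G at 4.00 h, while gamma needed 6.00 h for 14.5%, so I took it that concentration counted and that Q had a partner. I therefore followed one X: at each moment it either turns over, at a pace proportional to Q times the E unused (assuming one E per G), or dies. With q the fraction of Q left, e the equivalents of E and a = e − 1, here 0.200, its accumulated work is S = ln[(q + a)/(q e)]/a.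

**Gamma's reach.** Reading from 12.0 h, past what I took for the dissolving of E, S stood at 0.379, 0.702 and 0.913. Its slope fell from 0.0248 h⁻¹ to 0.0141 h⁻¹, which reads as a decay of 0.0406 h⁻¹, a half-life of X of 17.1 h. Carried on, this gave 1.10 as the reach, the work S that one X has done by 3.0 d, so G of 59.6%. Fresh X at dawn added to S, and I reckoned 72.0%. My doubt was J: no reading shows it, so my count of E left might stand high.

**The forecast.** It gave 58.5%, dawn as the remedy, 61% after winter and 76% after dawn, saying “Fresh X takes Q from 41 to about 23”; my dawn figure stood lower.

**The result.** The flask gave 58.1%, dawn with a gain of 8.9 percentage points, 59.9% after winter and 67.0% after dawn.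

    Q + L + X → X + G (k = 0.130 L² mol⁻² min⁻¹)
    J + L + X → X + D (k = 0.0220 L² mol⁻² min⁻¹)
    E ⇌ L, rate k3*(cs3 - [L]) while solid is left; crystals form when [L] > cs3 (solubility = 0.370 M, k = 0.00730 min⁻¹)
    X → Z (k = 6.30 × 10⁻⁴ min⁻¹)

At 72.0 h E charged less G made came to 0.248 M, but the flask held L at 0.138 M, less, with D at 0.110 M. At 72.0 h the neighbour with 0.720 equiv of E held X at 6.58%, as the flask did, so I gave it the same reach 1.10. That put its Q at 59.5%, and it held 59.9% of Q with 40.1% of G.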